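**Retrosynthetic overview**
1. Target 12 ⇐ O‑debenzylation of 11.
2. 11 ⇐ syn hydroboration–oxidation of the (E)‑arylidene oxolane 9; this makes the C7'–O bond and sets C7' and C8'.
3. 9 ⇐ key C7–O bond: catalytic enantioselective ring closure of the achiral diene diol 7 through a p‑quinone methide; this forms the only ring (the oxolane) and sets C7 and C8.
4. 7 ⇐ hydride reduction of half‑ester 6 ⇐ two successive Stobbe condensations of dimethyl succinate 2 with vanillin 1 and O‑benzylvanillin 5.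

Assumption: lignan numbering is used (C7/C8/C9 on the half whose aryl group sits on the oxolane, primes on the other half). TRIP is 3,3'‑bis(2,4,6‑triisopropylphenyl)‑1,1'‑binaphthyl‑2,2'‑diyl hydrogen phosphate; its sense of induction in step 4 is not assigned in advance.

**Step 1**
Reactants: 1 vanillin (4‑hydroxy‑3‑methoxybenzaldehyde); 2 dimethyl succinate
Product: 4 dimethyl (E)‑2‑(4‑hydroxy‑3‑methoxybenzylidene)succinate, via Stobbe half‑ester 3 (not isolated)
Conditions: LiOMe (3 equiv), MeOH, reflux; then conc. H2SO4 (to pH 1), MeOH, reflux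
Reagents that add atoms: methanol (CO)
Why: Stobbe condensation of the succinate enolate with vanillin (run on its lithium phenoxide) gives the E half‑ester 3, the aryl group ending trans to the conjugated ester, and Fischer esterification in the same methanol gives 4; no stereocentre is formed.

**Step 2**
Reactants: 4 dimethyl (E)‑2‑(4‑hydroxy‑3‑methoxybenzylidene)succinate; 5 4‑(benzyloxy)‑3‑methoxybenzaldehyde
Product: 6 (2E,3E)‑4‑[4‑(benzyloxy)‑3‑methoxyphenyl]‑2‑[(4‑hydroxy‑3‑methoxyphenyl)methylidene]‑3‑(methoxycarbonyl)but‑3‑enoic acid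
Conditions: LiOMe (4 equiv), MeOH, reflux; then 1 M HCl, 0 °C
Reagents that add atoms: none
Why: A second Stobbe condensation at the only remaining acidic CH2 of 4 (extra base covers the phenoxide) installs the second arylidene with thermodynamic E geometry, which fixes the E,E diene needed in steps 4 and 5; no stereocentre is formed.

**Step 3**
Reactants: 6 (2E,3E)‑half‑ester
Product: 7 (2E,3E)‑2‑{[4‑(benzyloxy)‑3‑methoxyphenyl]methylidene}‑3‑[(4‑hydroxy‑3‑methoxyphenyl)methylidene]butane‑1,4‑diol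
Conditions: LiAlH4 (5 equiv), THF, −20 to 0 °C; then aq. potassium sodium tartrate
Reagents that add atoms: none
Why: Hydride 1,2‑reduction (LiAlH4) of the ester and the carboxylate gives the two allylic alcohols at or below 0 °C and leaves both styrene double bonds, their E geometry, the phenol and the benzyl ether untouched; no stereocentre is formed.

**Step 4**
Reactants: 7 diene diol
Product: 9 4‑[(2R,3S,4E)‑4‑{[4‑(benzyloxy)‑3‑methoxyphenyl]methylidene}‑3‑(hydroxymethyl)oxolan‑2‑yl]‑2‑methoxyphenol, via p‑quinone methide 8 (not isolated)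
Conditions: TRIP (10 mol%, whichever enantiomer leads to (2R,3S)‑9), CH2Cl2 (0.02 M), 0 °C to rt
Reagents that add atoms: none
Why: Proposed new method: a chiral phosphoric acid‑catalysed enantioselective 5‑exo hydroalkoxylation of a p‑hydroxystyrene through its quinone methide tautomer, in which the acid, held by the phenol O–H, protonates C8 and takes back the phenol proton so that only the free‑phenol styrene (the benzyl‑protected one cannot become a neutral quinone methide) gives 8, and the C9'–OH, hydrogen‑bonded to the phosphoryl oxygen of the same catalyst that binds the quinone methide carbonyl, then adds to C7 in an oxa‑1,6‑addition; the catalyst selects the C7 face (R) and the preferred trans arrangement of aryl and CH2OH fixes C8 (S), either by dynamic kinetic resolution of 8 (7 and 8 interconvert) or, if protonation is irreversible, by catalyst‑controlled anti addition of H and O across the E alkene; the closest known reaction types are chiral phosphoric acid‑catalysed 1,6‑additions of O‑nucleophiles to p‑quinone methides made in situ and Brønsted acid‑catalysed asymmetric hydroalkoxylation of alkenols, neither shown on a bis(styryl) diol where the catalyst must choose one styrene and one hydroxyl and set two stereocentres.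

**Step 5**
Reactants: 9 (E)‑arylidene oxolane
Product: 11 4‑[(2R,3S,4S)‑4‑{(S)‑[4‑(benzyloxy)‑3‑methoxyphenyl](hydroxy)methyl}‑3‑(hydroxymethyl)oxolan‑2‑yl]‑2‑methoxyphenol, via benzylic alkylborane 10 (not isolated)
Conditions: BH3·SMe2 (4 equiv), THF, 0 °C to rt; then NaBO3·4H2O, THF/H2O, rt
Reagents that add atoms: sodium perborate tetrahydrate ([Na+].[Na+].O[B-]1(O)OO[B-](O)(O)OO1.O.O.O.O.O.O)
Why: Hydroboration–oxidation: BH3 adds syn across the E trisubstituted styrene with boron on the less substituted benzylic C7' and hydrogen on C8' from the face opposite the CH2OH on C8 (pushed pseudo‑axial by allylic strain with the cis aryl), and the C–B bond is oxidised with retention, so facial choice sets C8' (S, cis to CH2OH) and the E geometry translates into C7' (S).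

**Step 6**
Reactants: 11 O‑benzyl ether
Product: 12 4‑[(2R,3S,4S)‑4‑[(S)‑hydroxy(4‑hydroxy‑3‑methoxyphenyl)methyl]‑3‑(hydroxymethyl)oxolan‑2‑yl]‑2‑methoxyphenol (target)
Conditions: H2 (1 atm), 10% Pd/C, EtOAc, rt, stopped at full O‑debenzylation
Reagents that add atoms: none
Why: Catalytic hydrogenolysis cleaves the aryl benzyl ether much faster than the benzylic C–O bonds of the oxolane and the carbinol under neutral conditions, so 12 is obtained with all four stereocentres untouched.

**Compound list**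
1 | vanillin (4‑hydroxy‑3‑methoxybenzaldehyde) | COc1cc(C=O)ccc1O | starting material
2 | dimethyl succinate | COC(=O)CCC(=O)OC | starting material
3 | (E)‑4‑(4‑hydroxy‑3‑methoxyphenyl)‑3‑(methoxycarbonyl)but‑3‑enoic acid (Stobbe half‑ester) | OC(=O)C/C(=C\c1ccc(O)c(OC)c1)C(=O)OC | intermediate
4 | dimethyl (E)‑2‑(4‑hydroxy‑3‑methoxybenzylidene)succinate | COC(=O)C/C(=C\c1ccc(O)c(OC)c1)C(=O)OC | intermediate
5 | 4‑(benzyloxy)‑3‑methoxybenzaldehyde | COc1cc(C=O)ccc1OCc1ccccc1 | starting material
6 | (2E,3E)‑4‑[4‑(benzyloxy)‑3‑methoxyphenyl]‑2‑[(4‑hydroxy‑3‑methoxyphenyl)methylidene]‑3‑(methoxycarbonyl)but‑3‑enoic acid | COc1cc(/C=C(C(=O)O)\C(C(=O)OC)=C/c2ccc(OCc3ccccc3)c(OC)c2)ccc1O | intermediate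
7 | (2E,3E)‑2‑{[4‑(benzyloxy)‑3‑methoxyphenyl]methylidene}‑3‑[(4‑hydroxy‑3‑methoxyphenyl)methylidene]butane‑1,4‑diol | COc1cc(/C=C(CO)\C(CO)=C/c2ccc(OCc3ccccc3)c(OC)c2)ccc1O | intermediate
8 | 4‑[(2S,3E)‑4‑[4‑(benzyloxy)‑3‑methoxyphenyl]‑2,3‑bis(hydroxymethyl)but‑3‑en‑1‑ylidene]‑2‑methoxycyclohexa‑2,5‑dien‑1‑one (p‑quinone methide; ring‑exocyclic C=C geometry not defined) | COC1=CC(=C[C@H](CO)/C(CO)=C\c2ccc(OCc3ccccc3)c(OC)c2)C=CC1=O | intermediate
9 | 4‑[(2R,3S,4E)‑4‑{[4‑(benzyloxy)‑3‑methoxyphenyl]methylidene}‑3‑(hydroxymethyl)oxolan‑2‑yl]‑2‑methoxyphenol | COc1cc(/C=C2/CO[C@@H](c3ccc(O)c(OC)c3)[C@@H]2CO)ccc1OCc1ccccc1 | intermediate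
10 | {(S)‑[4‑(benzyloxy)‑3‑methoxyphenyl][(3S,4S,5R)‑5‑(4‑hydroxy‑3‑methoxyphenyl)‑4‑(hydroxymethyl)oxolan‑3‑yl]methyl}borane (drawn with free OH groups; these are borate esters until work‑up) | COc1cc([C@@H](B)[C@@H]2CO[C@@H](c3ccc(O)c(OC)c3)[C@@H]2CO)ccc1OCc1ccccc1 | intermediate
11 | 4‑[(2R,3S,4S)‑4‑{(S)‑[4‑(benzyloxy)‑3‑methoxyphenyl](hydroxy)methyl}‑3‑(hydroxymethyl)oxolan‑2‑yl]‑2‑methoxyphenol | COc1cc([C@@H](O)[C@@H]2CO[C@@H](c3ccc(O)c(OC)c3)[C@@H]2CO)ccc1OCc1ccccc1 | intermediate
12 | 4‑[(2R,3S,4S)‑4‑[(S)‑hydroxy(4‑hydroxy‑3‑methoxyphenyl)methyl]‑3‑(hydroxymethyl)oxolan‑2‑yl]‑2‑methoxyphenol | COc1cc([C@@H](O)[C@@H]2CO[C@@H](c3ccc(O)c(OC)c3)[C@@H]2CO)ccc1O | target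

**Step count and risks**
Total steps: 6. Longest linear sequence: 6 (from vanillin).

The three steps most likely to fail:

Step 4 (the new reaction). The acid may give low enantioselectivity, may close the 1,4‑diol by dehydration to a 3,4‑bis(arylidene)oxolane, or may protonate the remote diene terminus. Fallback with known chemistry, setting out from 7: an achiral Brønsted acid (diphenyl phosphate, (PhO)2P(O)OH, 10 mol%, CH2Cl2, 0 °C) effects the same quinone methide cyclisation without asymmetric induction and gives trans product as a racemate, that is 9 together with its enantiomer ent‑9 F4. Lipase‑catalysed kinetic resolution (Candida antarctica lipase B, vinyl acetate, MTBE, 30 °C; a lipase is chosen that acylates the unwanted antipode) converts the primary alcohol of ent‑9 into ent‑9 acetate F5, which is removed by chromatography. Unreacted 9 (at most 50%) comes back to the route at 9.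

Step 5. The C7 aryl group lies on the face the borane must attack, so facial selectivity at C8' is uncertain, and some boron may go to C8'. Fallback, setting out from 9: radical Markovnikov hydration by hydrogen atom transfer (tris(2,2,6,6‑tetramethylheptane‑3,5‑dionato)manganese, Mn(dpm)3, PhSiH3, O2, i‑PrOH/CH2Cl2, 0 °C) puts H on C8' from the less hindered face and gives 11 mixed with its C7' epimer F6. MnO2 (CH2Cl2, rt) oxidises only the benzylic carbinol of both to the aryl ketone F7. Reagent‑controlled reduction with (R)‑1‑methyl‑3,3‑diphenyl‑tetrahydro‑1H,3H‑pyrrolo[1,2‑c][1,3,2]oxazaborole (20 mol%) and BH3·SMe2 (the enantiomer that gives the S carbinol when aryl is the large group) comes back to the route at 11. Here C8' and C7' are set in separate events.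

Step 2. The phenoxide‑bearing ester 4 may condense sluggishly or give E/Z mixtures. Fallback, setting out from 2 and 5 with the order of assembly inverted so that the enolate partner carries no phenoxide: Stobbe condensation (NaOMe, MeOH, reflux) gives (E)‑4‑[4‑(benzyloxy)‑3‑methoxyphenyl]‑3‑(methoxycarbonyl)but‑3‑enoic acid F1, esterified in the same pot (H2SO4, MeOH) to dimethyl (E)‑2‑[4‑(benzyloxy)‑3‑methoxybenzylidene]succinate F2. F2 is condensed with vanillin 1 under the LiOMe/MeOH conditions of step 1 to give the regioisomeric half‑ester (2E,3E)‑2‑{[4‑(benzyloxy)‑3‑methoxyphenyl]methylidene}‑4‑(4‑hydroxy‑3‑methoxyphenyl)‑3‑(methoxycarbonyl)but‑3‑enoic acid F3. LiAlH4 reduction of F3 as in step 3 comes back to the route at 7.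

Further compounds
F1 | step 2 | (E)‑4‑[4‑(benzyloxy)‑3‑methoxyphenyl]‑3‑(methoxycarbonyl)but‑3‑enoic acid (not isolated) | OC(=O)C/C(=C\c1ccc(OCc2ccccc2)c(OC)c1)C(=O)OC
F2 | step 2 | dimethyl (E)‑2‑[4‑(benzyloxy)‑3‑methoxybenzylidene]succinate | COC(=O)C/C(=C\c1ccc(OCc2ccccc2)c(OC)c1)C(=O)OC
F3 | step 2 | (2E,3E)‑2‑{[4‑(benzyloxy)‑3‑methoxyphenyl]methylidene}‑4‑(4‑hydroxy‑3‑methoxyphenyl)‑3‑(methoxycarbonyl)but‑3‑enoic acid | COc1cc(/C=C(C(=O)OC)\C(C(=O)O)=C/c2ccc(OCc3ccccc3)c(OC)c2)ccc1O
F4 | step 4 | ent‑9, 4‑[(2S,3R,4E)‑4‑{[4‑(benzyloxy)‑3‑methoxyphenyl]methylidene}‑3‑(hydroxymethyl)oxolan‑2‑yl]‑2‑methoxyphenol | COc1cc(/C=C2/CO[C@H](c3ccc(O)c(OC)c3)[C@H]2CO)ccc1OCc1ccccc1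
F5 | step 4 | ent‑9 acetate, [(2S,3R,4E)‑4‑{[4‑(benzyloxy)‑3‑methoxyphenyl]methylidene}‑2‑(4‑hydroxy‑3‑methoxyphenyl)oxolan‑3‑yl]methyl acetate | COc1cc(/C=C2/CO[C@H](c3ccc(O)c(OC)c3)[C@H]2COC(C)=O)ccc1OCc1ccccc1
F6 | step 5 | C7' epimer of 11, 4‑[(2R,3S,4S)‑4‑{(R)‑[4‑(benzyloxy)‑3‑methoxyphenyl](hydroxy)methyl}‑3‑(hydroxymethyl)oxolan‑2‑yl]‑2‑methoxyphenol | COc1cc([C@H](O)[C@@H]2CO[C@@H](c3ccc(O)c(OC)c3)[C@@H]2CO)ccc1OCc1ccccc1
F7 | step 5 | [4‑(benzyloxy)‑3‑methoxyphenyl][(3S,4S,5R)‑5‑(4‑hydroxy‑3‑methoxyphenyl)‑4‑(hydroxymethyl)oxolan‑3‑yl]methanone | COc1cc(C(=O)[C@@H]2CO[C@@H](c3ccc(O)c(OC)c3)[C@@H]2CO)ccc1OCc1ccccc1
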